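**Assumption:** ring positions use labdane numbering (C1–C10, gem-dimethyl on C4, angular methyl on C10, side chain from C9; α = face opposite the C10 methyl); commercial reagents and catalysts are not numbered; SMILES are authoritative for stereochemistry.

## Retrosynthetic overview

1. The 12-OOH comes from SN2 inversion of H2O2 on a (12S)-dienyl mesylate; C12–C13 and the diene come from a catalyst-controlled homoallenylboration of a C12 aldehyde.
2. C11–C12 comes from hydroformylation of a C9 exocyclic methylene, itself from a C9 ketone; the 7,8-oxygens come from OsO4 on Δ7 followed by oxidation/reduction at C7.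
3. The decalin comes from a catalytic enantioselective Diels–Alder reaction that desymmetrises 2,6-dimethylbenzoquinone (from 2,6-dimethylphenol) with 4-methylpenta-1,3-diene.
4. Ring order: ring B (the former arene) first, ring A by [4+2], then kinetic C5 protonation to the trans-decalin, side chain last.

## Route

**Step 1**
Reactants: 1 2,6-dimethylphenol
Product: 2 2,6-dimethyl-1,4-benzoquinone
Conditions: O2 (1 atm), Co(salen) 5 mol %, DMF, 25 °C
Reagents that add atoms: dioxygen, O=O
Why: Cobalt–salen aerobic para-oxidation (oxidative dearomatisation) of a 2,6-dialkylphenol gives the C2v-symmetric quinone that already carries the future C8 and C10 methyls.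

**Step 2**
Reactants: 2 2,6-dimethyl-1,4-benzoquinone; 3 4-methylpenta-1,3-diene
Product: 4 (4aR,8aS)-2,5,5,8a-tetramethyl-4a,5,8,8a-tetrahydronaphthalene-1,4-dione (cis-fused adduct)
Conditions: (R)-o-tolyl-CBS-oxazaborolidine·HNTf2 20 mol %, 3 (5 equiv), CH2Cl2, −78 → −30 °C
Reagents that add atoms: none
Why: Oxazaborolidinium-catalysed enantioselective Diels–Alder desymmetrisation: the cation binds the unhindered C6 carbonyl, selects one of the two enantiotopic faces of either MeC=CH bond, and the diene CH2 terminus bonds to the methyl-bearing β-carbon (sets C10) while CMe2 closes on C5; the Z-methyl of the diene makes this asynchronous cycloaddition the bold step, and the catalyst hand is assigned by the published model (the antipode is equally available if the sense proves opposite).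

**Step 3**
Reactants: 4 cis-fused adduct
Product: 7 6β-hydroxy-11,12,13,14,15,16-hexanorlabda-2,7-dien-9-one, via lithium C5 enolate 5 (not isolated), via trans-enedione 6 (not isolated)
Conditions: LiHMDS (1.05 equiv), THF, −78 °C; AcOH (1.1 equiv), −78 °C; then CeCl3·7H2O, MeOH, NaBH4, −78 °C
Reagents that add atoms: none
Why: Kinetic (Zimmerman-type) protonation of the C5 enolate anti to the axial C10 methyl gives the 5α-H trans-enedione, which is used without equilibration because the 4,4-dimethyl/6-oxo interaction probably favours cis thermodynamically; in-situ Luche reduction then takes the less hindered C6 carbonyl from the open α face (6β-OH) and removes the epimerisable ketone.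

**Step 4**
Reactants: 7 6β-hydroxy-hexanorlabda-2,7-dien-9-one
Product: 8 6β-hydroxy-11,12,13,14,15,16-hexanorlabd-7-en-9-one
Conditions: H2 (1 atm), RhCl(PPh3)3 5 mol %, benzene/EtOH 1:1, 25 °C
Reagents that add atoms: none
Why: Wilkinson hydrogenation reduces the isolated cis-disubstituted Δ2 alkene and leaves the trisubstituted enone alkene; no stereocentre is formed.

**Step 5**
Reactants: 8 6β-hydroxy-hexanorlabd-7-en-9-one
Product: 9 12,13,14,15,16-pentanorlabda-7,9(11)-dien-6β-ol
Conditions: Ph3PCH3Br (4 equiv), KOtBu (4 equiv), toluene, 0 → 90 °C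
Reagents that add atoms: methylenetriphenylphosphorane (made in situ), C=P(c1ccccc1)(c1ccccc1)c1ccccc1
Why: Wittig methylenation of the only carbonyl, a non-enolisable hindered enone; the 6-OH rides through as its potassium alkoxide, which also suppresses γ-deprotonation.

**Step 6**
Reactants: 9 pentanorlabda-7,9(11)-dien-6β-ol
Product: 10 12,13,14,15,16-pentanorlabd-9(11)-ene-6β,7α,8α-triol
Conditions: OsO4 2 mol %, NMO (1.5 equiv), acetone/H2O 5:1, 0 → 25 °C
Reagents that add atoms: N-methylmorpholine N-oxide, C[N+]1([O-])CCOCC1; water, O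
Why: Upjohn dihydroxylation takes the electron-rich trisubstituted Δ7 rather than the hindered 1,1-disubstituted Δ9(11), from the α face (anti to the axial C10 methyl and to the allylic 6β-OH); this sets C8 as 8α-OH/8β-Me and gives 7α-OH.

**Step 7**
Reactants: 10 6β,7α,8α-triol
Product: 11 6β,8α-dihydroxy-12,13,14,15,16-pentanorlabd-9(11)-en-7-one
Conditions: Dess–Martin periodinane (1.2 equiv), NaHCO3, CH2Cl2, 0 °C
Reagents that add atoms: none
Why: Dess–Martin oxidation reaches only the exposed 7α-OH (6β-OH is buried under three syn-axial methyls, 8-OH is tertiary); C6 stays an alcohol so C5 cannot epimerise.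

**Step 8**
Reactants: 11 7-ketone
Product: 12 12,13,14,15,16-pentanorlabd-9(11)-ene-6β,7β,8α-triol
Conditions: NaBH4, MeOH, −20 °C
Reagents that add atoms: none
Why: Borohydride reduction with axial hydride delivery from the α face (β face blocked by 6β-OH and 8β-Me) gives the equatorial 7β-OH, a net inversion at C7.

**Step 9**
Reactants: 12 6β,7β,8α-triol
Product: 14 7β-acetoxy-6β,8α-bis(triethylsilyloxy)-12,13,14,15,16-pentanorlabd-9(11)-ene, via 7-acetate 13 (not isolated)
Conditions: Ac2O (1.2 equiv), pyridine, CH2Cl2, 0 → 25 °C; then 2,6-lutidine, TESOTf (4 equiv), 0 → 25 °C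
Reagents that add atoms: acetic anhydride, CC(=O)OC(C)=O; triethylsilyl triflate, CC[Si](CC)(CC)OS(=O)(=O)C(F)(F)F
Why: Selective acylation of the only unhindered (equatorial 7β) hydroxyl, as in 7-deacetylforskolin, then silyl triflate capping of the 6β and tertiary 8α hydroxyls so that O8 cannot later close the 8,12-ether onto an activated C12.

**Step 10**
Reactants: 14 bis-TES 7-acetate
Product: 15 7β-acetoxy-6β,8α-bis(triethylsilyloxy)-13,14,15,16-tetranorlabdan-12-al
Conditions: Rh(acac)(CO)2 2 mol %, tris(2,4-di-tert-butylphenyl) phosphite 8 mol %, CO/H2 1:1 (20 bar), toluene, 80 °C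
Reagents that add atoms: carbon monoxide, [C-]#[O+]
Why: Rhodium hydroformylation of a 1,1-disubstituted alkene is linear-selective (Keulemans rule), and Rh–H delivers hydrogen to C9 from the α face (β face blocked by the 8β and 10β methyls), giving 9α-H with C11 equatorial.

**Step 11**
Reactants: 16 allenylboronic acid pinacol ester
Product: 18 buta-2,3-dien-1-ylboronic acid pinacol ester, via chloromethyl boronate complex 17 (not isolated)
Conditions: BrCH2Cl (1.3 equiv), n-BuLi (1.2 equiv), THF, −78 → 25 °C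
Reagents that add atoms: bromochloromethane (as LiCH2Cl), ClCBr
Why: Matteson homologation: in-situ LiCH2Cl adds to boron and the allenyl group undergoes a 1,2-shift with loss of chloride.

**Step 12**
Reactants: 15 C12 aldehyde; 18 buta-2,3-dien-1-ylboronic acid pinacol ester
Product: 20 (12S)-7β-acetoxy-6β,8α-bis(triethylsilyloxy)labda-13(16),14-dien-12-ol, via O-boryl adduct 19 (not isolated)
Conditions: (R)-TRIP 5 mol %, 4 Å MS, toluene, −30 °C; aq. NaHCO3 work-up
Reagents that add atoms: none
Why: Chiral-phosphoric-acid-catalysed homoallenylboration through a closed chair transition state: the central allene carbon bonds to the aldehyde to give the 2-substituted buta-1,3-diene, and the catalyst sets C12 as S (same facial sense as CPA allylborations; the antipodal acid gives the epimer).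

**Step 13**
Reactants: 20 (12S)-dienyl alcohol
Product: 23 (12R)-7β-acetoxy-12-hydroperoxylabda-13(16),14-diene-6β,8α-diol, via C12 mesylate 21 (not isolated), via bis-TES hydroperoxide 22 (not isolated)
Conditions: MsCl, Et3N, CH2Cl2, −40 °C; 50 % aq. H2O2 (30 equiv), KOH (3 equiv), THF/MeOH 5:1, −20 °C; then HF·pyridine, THF/pyridine, 0 °C
Reagents that add atoms: hydrogen peroxide, OO
Why: Williams–Mosher-type SN2 perhydrolysis of the allylic mesylate inverts C12 to R while the silyl ether on O8 blocks 8,12-ether formation; fluoride then removes both TES groups without touching the acetate or the hydroperoxide.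

## Compound list

1 | 2,6-dimethylphenol | Cc1cccc(C)c1O | starting material
2 | 2,6-dimethyl-1,4-benzoquinone | CC1=CC(=O)C=C(C)C1=O | intermediate
3 | 4-methylpenta-1,3-diene | C=CC=C(C)C | starting material
4 | (4aR,8aS)-2,5,5,8a-tetramethyl-4a,5,8,8a-tetrahydronaphthalene-1,4-dione (cis, 5β-H) | O=C1C(C)=CC(=O)[C@@H]2C(C)(C)C=CC[C@@]21C | intermediate
5 | lithium C5(6)-enolate of 4 | [Li+].[O-]C1=C2C(C)(C)C=CC[C@]2(C)C(=O)C(C)=C1 | intermediate
6 | (4aS,8aS)-2,5,5,8a-tetramethyl-4a,5,8,8a-tetrahydronaphthalene-1,4-dione (trans, 5α-H) | O=C1C(C)=CC(=O)[C@H]2C(C)(C)C=CC[C@@]21C | intermediate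
7 | 6β-hydroxy-11,12,13,14,15,16-hexanorlabda-2,7-dien-9-one | O=C1C(C)=C[C@@H](O)[C@H]2C(C)(C)C=CC[C@@]21C | intermediate
8 | 6β-hydroxy-11,12,13,14,15,16-hexanorlabd-7-en-9-one | O=C1C(C)=C[C@@H](O)[C@H]2C(C)(C)CCC[C@@]21C | intermediate
9 | 12,13,14,15,16-pentanorlabda-7,9(11)-dien-6β-ol | C=C1C(C)=C[C@@H](O)[C@H]2C(C)(C)CCC[C@@]21C | intermediate
10 | 12,13,14,15,16-pentanorlabd-9(11)-ene-6β,7α,8α-triol | C=C1[C@](C)(O)[C@H](O)[C@@H](O)[C@H]2C(C)(C)CCC[C@@]21C | intermediate
11 | 6β,8α-dihydroxy-12,13,14,15,16-pentanorlabd-9(11)-en-7-one | C=C1[C@](C)(O)C(=O)[C@@H](O)[C@H]2C(C)(C)CCC[C@@]21C | intermediate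
12 | 12,13,14,15,16-pentanorlabd-9(11)-ene-6β,7β,8α-triol | C=C1[C@](C)(O)[C@@H](O)[C@@H](O)[C@H]2C(C)(C)CCC[C@@]21C | intermediate
13 | 7β-acetoxy-12,13,14,15,16-pentanorlabd-9(11)-ene-6β,8α-diol | C=C1[C@](C)(O)[C@@H](OC(C)=O)[C@@H](O)[C@H]2C(C)(C)CCC[C@@]21C | intermediate
14 | 7β-acetoxy-6β,8α-bis(triethylsilyloxy)-12,13,14,15,16-pentanorlabd-9(11)-ene | C=C1[C@](C)(O[Si](CC)(CC)CC)[C@@H](OC(C)=O)[C@@H](O[Si](CC)(CC)CC)[C@H]2C(C)(C)CCC[C@@]21C | intermediate
15 | 7β-acetoxy-6β,8α-bis(triethylsilyloxy)-13,14,15,16-tetranorlabdan-12-al | O=CC[C@H]1[C@](C)(O[Si](CC)(CC)CC)[C@@H](OC(C)=O)[C@@H](O[Si](CC)(CC)CC)[C@H]2C(C)(C)CCC[C@@]21C | intermediate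
16 | allenylboronic acid pinacol ester | C=C=CB1OC(C)(C)C(C)(C)O1 | starting material
17 | lithium allenyl(chloromethyl) pinacol boronate complex | [Li+].ClC[B-]1(C=C=C)OC(C)(C)C(C)(C)O1 | intermediate
18 | buta-2,3-dien-1-ylboronic acid pinacol ester | C=C=CCB1OC(C)(C)C(C)(C)O1 | intermediate
19 | 12-O-(pinacolatoboryl) derivative of 20 | C=CC(=C)[C@H](C[C@H]1[C@](C)(O[Si](CC)(CC)CC)[C@@H](OC(C)=O)[C@@H](O[Si](CC)(CC)CC)[C@H]2C(C)(C)CCC[C@@]21C)OB1OC(C)(C)C(C)(C)O1 | intermediate
20 | (12S)-7β-acetoxy-6β,8α-bis(triethylsilyloxy)labda-13(16),14-dien-12-ol | C=CC(=C)[C@H](C[C@H]1[C@](C)(O[Si](CC)(CC)CC)[C@@H](OC(C)=O)[C@@H](O[Si](CC)(CC)CC)[C@H]2C(C)(C)CCC[C@@]21C)O | intermediate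
21 | (12S)-12-methanesulfonate of 20 | C=CC(=C)[C@H](C[C@H]1[C@](C)(O[Si](CC)(CC)CC)[C@@H](OC(C)=O)[C@@H](O[Si](CC)(CC)CC)[C@H]2C(C)(C)CCC[C@@]21C)OS(C)(=O)=O | intermediate
22 | (12R)-7β-acetoxy-12-hydroperoxy-6β,8α-bis(triethylsilyloxy)labda-13(16),14-diene | C=CC(=C)[C@@H](C[C@H]1[C@](C)(O[Si](CC)(CC)CC)[C@@H](OC(C)=O)[C@@H](O[Si](CC)(CC)CC)[C@H]2C(C)(C)CCC[C@@]21C)OO | intermediate
23 | (12R)-7β-acetoxy-12-hydroperoxylabda-13(16),14-diene-6β,8α-diol (CNP0356983.1) | C=CC(=C)[C@@H](C[C@H]1[C@](C)(O)[C@@H](OC(C)=O)[C@@H](O)[C@H]2C(C)(C)CCC[C@@]21C)OO | target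

## Step count and risks

Total steps: 13. Longest linear sequence: 12 (steps 1–10, 12, 13; step 11 is the side branch).

**Step 2 (Diels–Alder with a Z-substituted diene).** The cis-methyl of 3 disfavours the s-cis conformer, so [2+2] adducts, diene oligomers or no reaction are possible. Fallback, setting out from 2 and returning at 4: mesityl oxide is silylated (TMSOTf, Et3N) to 4-methyl-2-(trimethylsilyloxy)penta-1,3-diene F1, a much more nucleophilic diene whose CH2 terminus is a silyl enol ether carbon. Under the same oxazaborolidinium catalyst it adds to 2 by a Mukaiyama–Michael/Michael sequence (formal [4+2], same regiochemistry) to give the 2-silyloxy cis-adduct F2. CsF/PhNTf2 converts this into the C2 enol triflate F3, and Pd(OAc)2/PPh3/HCO2H/Bu3N reduces the triflate to the Δ2 alkene, which is 4.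

**Step 3 (kinetic trans ring fusion).** Deprotonation may occur at the C8 methyl (γ) instead of C5, and C-protonation may be poorly face-selective or equilibrate back to cis before reduction. Fallback, setting out from 4 (through enolate 5) and returning at 6: the enolate is quenched with NBS to the 5α-bromo enedione F4, and the bromide is removed with (Me3Si)3SiH and Et3B/air in toluene at −78 °C. The planar C5 radical takes hydrogen from the bulky silane on the face anti to the C10 methyl, irreversibly and without base, to give trans-enedione 6, which is reduced under the Luche conditions of step 3 to 7.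

**Step 13 (SN2 perhydrolysis of a 2-substituted allylic mesylate).** SN2′ attack at C16, ionisation with loss of C12 configuration, or perhydrolysis of the 7-acetate may compete. Fallback, setting out from 13 (step 9 stopped after acetylation) and returning at 23: commercial (E)-3-iodo-2-methylprop-2-en-1-ol is oxidised (MnO2) to (E)-3-iodo-2-methylprop-2-enal F5 and methylenated (Ph3P=CH2) to (E)-1-iodo-2-methylbuta-1,3-diene F6. Compound 13 is hydroborated with excess 9-BBN (H to C9 from the α face) to the C11 B-alkyl-9-BBN F7, which is coupled with F6 (Pd(dppf)Cl2, Cs2CO3, DMF/H2O) to 7β-acetoxylabda-12E,14-diene-6β,8α-diol F8. A Schenck ene reaction (O2, hν, tetraphenylporphyrin, CH2Cl2, −20 °C) abstracts a C16 hydrogen and places OOH on C12. This gives 23 together with its 12S epimer, the 13-hydroperoxide and the 12,15-endoperoxide, so C12 control is given up and 23 is isolated by HPLC.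

## Further compounds

F1 | step 2 | 4-methyl-2-(trimethylsilyloxy)penta-1,3-diene | C=C(O[Si](C)(C)C)C=C(C)C
F2 | step 2 | (4aR,8aS)-2,5,5,8a-tetramethyl-7-(trimethylsilyloxy)-4a,5,8,8a-tetrahydronaphthalene-1,4-dione | O=C1C(C)=CC(=O)[C@@H]2C(C)(C)C=C(O[Si](C)(C)C)C[C@@]21C
F3 | step 2 | corresponding C2 enol triflate (7-triflyloxy analogue of 4) | O=C1C(C)=CC(=O)[C@@H]2C(C)(C)C=C(OS(=O)(=O)C(F)(F)F)C[C@@]21C
F4 | step 3 | 5α-bromo-11,12,13,14,15,16-hexanorlabda-2,7-diene-6,9-dione | O=C1C(C)=CC(=O)[C@@]2(Br)C(C)(C)C=CC[C@@]21C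
F5 | step 13 | (E)-3-iodo-2-methylprop-2-enal | O=C/C(C)=C/I
F6 | step 13 | (E)-1-iodo-2-methylbuta-1,3-diene | C=C/C(C)=C/I
F7 | step 13 | 11-(9-borabicyclo[3.3.1]nonan-9-yl)-7β-acetoxy-12,13,14,15,16-pentanorlabdane-6β,8α-diol | C(B1C2CCCC1CCC2)[C@H]3[C@](C)(O)[C@@H](OC(C)=O)[C@@H](O)[C@H]4C(C)(C)CCC[C@@]43C
F8 | step 13 | 7β-acetoxylabda-12E,14-diene-6β,8α-diol | C=C/C(C)=C/C[C@H]1[C@](C)(O)[C@@H](OC(C)=O)[C@@H](O)[C@H]2C(C)(C)CCC[C@@]21C
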